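**Plan**

- Labdane numbering is used: ring A = C1–C5, C10; ring B = C5–C10; oxolane = C9, C11, C12, C13, O; dihydrofuran = C13, C14, C15, O, C16; C17 is the methyl on C8.
- Enabling feature: on the oxolane the exocyclic carbons C8 (on C9) and C16 (on C13) are cis, so joining them by a C8=C16 bond turns the oxolane into a 7-oxabicyclo[2.2.1]heptadiene, the adduct of a furan and an alkyne.
- Cuts, in retrosynthetic order: C14=C15/C15–O (enol ether from a lactol), the C19 silyl ether, C8–C17 with the acetate (methyl addition to a C8 ketone), C8/C16 rejoined as an alkene (ozonolysis retron), then C8–C9 and C13–C16 (furan plus tethered ynone), C7–C8 (Weinreb amide plus ethynyl), C9–C11 and C13–O (acid chloride plus alkyne, then cycloisomerisation), and C8, C11–C14 of (+)-podocarpic acid (arene degradation).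
- Forward order: ring A from the chiral pool, then the furan, then ring B and the oxygen bridge in one cycloaddition, then the oxolane by ozonolysis, the spiro acetal ring, and last the dihydrofuran.
- Stereochemistry: C4, C5 and C10 come from (+)-podocarpic acid; C9 and C13 are set in the cycloaddition (mutual configuration by the cage, face by a chair-like ring B); C8 is set by methyl addition anti to the 10β-methyl group.

Key step: step 11

Remark on the chemistry: (+)-podocarpic acid is taken as a purchasable chiral-pool compound; the C7 carbinol of 19–27 is drawn as the expected 7β epimer (the 7α epimer would converge at 28), and C15 of 24–30 is an anomeric mixture that converges at 31.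

**Route**

Step 1
Reactants: 1 (+)-podocarpic acid
Product: 2 podocarpa-8,11,13-triene-12,19-diol
Conditions: LiAlH4 (excess), THF, reflux
Reagents that add atoms: none
Why: Hydride reduction of the hindered axial carboxylic acid (LiAlH4 reduction) gives the neopentyl C19 carbinol and leaves the ring A stereocentres C4, C5 and C10 of the chiral-pool acid untouched.

Step 2
Reactants: 2 podocarpa-8,11,13-triene-12,19-diol
Product: 3 12,19-bis(triisopropylsilyloxy)podocarpa-8,11,13-triene
Conditions: TIPSOTf, 2,6-lutidine, CH2Cl2, 0 °C to rt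
Reagents that add atoms: triisopropylsilyl trifluoromethanesulfonate, CC(C)[Si](C(C)C)(C(C)C)OS(=O)(=O)C(F)(F)F
Why: Silyl ether formation with the silyl triflate caps the phenol and the hindered C19 alcohol in one operation, and the C19 ether is kept until the last step.

Step 3
Reactants: 3 12,19-bis(triisopropylsilyloxy)podocarpa-8,11,13-triene
Product: 4 12,19-bis(triisopropylsilyloxy)podocarpa-8,11,13-trien-7-one
Conditions: CrO3, AcOH/H2O, rt
Reagents that add atoms: chromium trioxide, O=[Cr](=O)=O
Why: Benzylic oxidation by hexavalent chromium can only occur at C7, the sole benzylic methylene (C9 sits on quaternary C10), and is assisted by the para silyloxy group.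

Step 4
Reactants: 4 12,19-bis(triisopropylsilyloxy)podocarpa-8,11,13-trien-7-one
Product: 5 seven-membered aryl lactone (oxygen inserted between C7 and C8)
Conditions: mCPBA, TFA (cat.), CH2Cl2, 0 °C to rt
Reagents that add atoms: 3-chloroperoxybenzoic acid, OOC(=O)c1cccc(Cl)c1
Why: Baeyer–Villiger oxidation of the aryl ketone should proceed with migration of the electron-rich aryl carbon C8 (para to the silyloxy group) in preference to the C6 methylene.

Step 5
Reactants: 5 seven-membered aryl lactone
Product: 6 phenol Weinreb amide (C7 amide on the C5 arm and C8 phenol on the aryl group at C10)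
Conditions: MeNHOMe·HCl, iPrMgCl, THF, −20 to 0 °C
Reagents that add atoms: N,O-dimethylhydroxylamine hydrochloride, CNOC.Cl
Why: The aryl ester is an activated acyl donor, so aminolysis by the magnesium amide opens the lactone to the C7 Weinreb amide and thereby differentiates C7 from C9 once and for all.

Step 6
Reactants: 6 phenol Weinreb amide
Product: 7 (1S,2S,3S)-2-[2-[methoxy(methyl)amino]-2-oxoethyl]-1,3-dimethyl-3-[(triisopropylsilyloxy)methyl]cyclohexane-1-carboxylic acid
Conditions: RuCl3·xH2O (cat.), NaIO4, EtOAc/MeCN/H2O, rt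
Reagents that add atoms: sodium periodate, [Na+].[O-]I(=O)(=O)=O; water, O
Why: RuO4 generated in the flask degrades the electron-rich hydroquinone-type ring and retains only its ipso carbon C9 as a carboxylic acid on C10 (oxidative arene degradation), which removes C8 and C11–C14 of the podocarpane.

Step 7
Reactants: 8 3-bromo-1,1-dimethoxypropane; 9 lithium acetylide ethylenediamine complex
Product: 10 5,5-dimethoxypent-1-yne
Conditions: DMSO, 10 °C to rt
Reagents that add atoms: none
Why: SN2 alkylation of the acetylide by the primary bromide gives the terminal alkyne that supplies C11–C15.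

Step 8
Reactants: 7 ring A carboxylic acid; 10 5,5-dimethoxypent-1-yne
Product: 12 alkynyl ketone C9(=O)–C11≡C12–CH2CH2CH(OMe)2 on C10, via acid chloride 11 (not isolated)
Conditions: 1-chloro-N,N,2-trimethylprop-1-en-1-amine, CH2Cl2, 0 °C to rt; then 10, PdCl2(PPh3)2 (cat.), CuI (cat.), Et3N, THF, rt
Reagents that add atoms: none
Why: Neutral conversion of the tertiary acid into its chloride followed by acyl Sonogashira coupling forms the C9–C11 bond under conditions to which the Weinreb amide, acetal and silyl ether are inert.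

Step 9
Reactants: 12 alkynyl ketone
Product: 14 furan Weinreb amide (5-(2,2-dimethoxyethyl)furan-2-yl on C10), via allenyl ketone 13 (not isolated)
Conditions: CuI (cat.), Et3N/DMA (1:7), 100 °C
Reagents that add atoms: none
Why: Base-mediated propargyl-to-allenyl isomerisation, copper-assisted attack of the C9 carbonyl oxygen on C13 and aromatisation give the 2,5-disubstituted furan (cycloisomerisation of an alkynyl ketone).

Step 10
Reactants: 14 furan Weinreb amide; 15 ethynylmagnesium bromide
Product: 16 furan ynone (C7(=O)–C8≡C16H on the C5 arm)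
Conditions: THF, 0 °C; inverse quench into cold aq. NaHSO4
Reagents that add atoms: none
Why: Acyl substitution of the Weinreb amide by the alkynyl Grignard reagent stops at the ketone stage (Weinreb ketone synthesis), and the acidic inverse quench keeps the liberated amine from adding to the ynone.

Step 11
Reactants: 16 furan ynone
Product: 17 oxanorbornadiene (bridgeheads C9 and C13; 9α-oxygen bridge; C11=C12; C8=C16 conjugated to the C7 ketone of ring B)
Conditions: PhMe (0.005 M), BHT (cat.), 110 °C
Reagents that add atoms: none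
Why: A concerted, thermally allowed [4+2] cycloaddition joins the electron-rich 2,5-dialkylfuran (C9, C11, C12, C13, with O as the future bridge) to the electron-poor ynone C8≡C16, the closest known reaction type being the intramolecular Diels–Alder reaction of furans with tethered alkynones. Ring B closes as a six-membered ring by C8–C9 bond formation through the four-atom tether C10–C5–C6–C7, and the 7-oxabicyclo[2.2.1]heptadiene closes by C13–C16 bond formation at the far furan terminus. C9 and C13 are created together and suprafacially, so the cage fixes their mutual configuration (C8 and C16 cis on the later oxolane). Their sense relative to ring A depends on which furan face is used: with the furan and the C5 arm both equatorial on the ring A chair, a chair-like ring B should place the small furan oxygen axial (α, anti to the 10β-methyl group) and the bulkier C11=C12 flank equatorial, away from the axial hydrogens on C1 and C5. Facial selectivity is thus the one selectivity that is needed and not guaranteed; regiochemistry is fixed by the tether, the quaternary bridgeheads prevent aromatisation of the adduct, and neutral thermal conditions spare the acetal and the silyl ether.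

Step 12
Reactants: 17 oxanorbornadiene
Product: 18 oxanorbornene enone (11,12-dihydro-17)
Conditions: KO2CN=NCO2K, AcOH, MeOH/CH2Cl2, 0 °C to rt
Reagents that add atoms: none
Why: Diimide reduction is fastest for strained, unpolarised cis-disubstituted double bonds, so C11=C12 should be saturated while the trisubstituted, conjugated C8=C16 bond is kept, and no stereocentre is formed.

Step 13
Reactants: 18 oxanorbornene enone
Product: 19 7β-allylic alcohol
Conditions: NaBH4, CeCl3·7H2O, MeOH, −78 to −20 °C
Reagents that add atoms: none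
Why: Luche reduction gives 1,2-reduction of the enone with hydride expected on the α face (axial delivery) to give the 7β-alcohol, a centre of no consequence because C7 is re-oxidised in step 19.

Step 14
Reactants: 19 7β-allylic alcohol
Product: 20 7β-benzyl ether
Conditions: NaH, BnBr, Bu4NI (cat.), THF, 0 °C to rt
Reagents that add atoms: benzyl bromide, BrCc1ccccc1
Why: Williamson etherification masks the C7 hydroxyl with a group that tolerates ozone at low temperature, hydride, mild acid and methyllithium and is later removed by neutral hydrogenolysis.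

Step 15
Reactants: 20 7β-benzyl ether
Product: 22 keto aldehyde (C8 ketone and C16 aldehyde cis on the oxolane), via ozonide 21 (not isolated)
Conditions: O3, CH2Cl2, −78 °C (stopped when 20 is consumed); then PPh3, −78 °C to rt
Reagents that add atoms: ozone, [O-][O+]=O
Why: Ozonolysis cleaves the only remaining C=C bond into the C8 ketone and the C16 aldehyde, and with C7 held at the alcohol oxidation level no 1,2-diketone can form.

Step 16
Reactants: 22 keto aldehyde
Product: 24 cyclic methyl acetal ketone (spiro 2-methoxyoxolane C13–C14–C15–O–C16), via hydroxy acetal 23 (not isolated)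
Conditions: NaBH(OAc)3, AcOH, CH2Cl2, rt; then PPTS (cat.), 4 Å MS, CH2Cl2, rt
Reagents that add atoms: none
Why: The acyloxyborohydride should reduce the aldehyde and not the hindered ketone (chemoselective hydride reduction), and acid then closes the C16 hydroxyl onto C15 with loss of methanol (transacetalisation) to give the five-membered acetal as a mixture of C15 anomers.

Step 17
Reactants: 24 cyclic methyl acetal ketone
Product: 26 8β-acetoxy-8α-methyl 7β-benzyl ether, via lithium alkoxide 25 (not isolated)
Conditions: MeLi, THF/Et2O, −78 °C; then Ac2O, DMAP (cat.), −78 °C to rt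
Reagents that add atoms: methyllithium, C[Li]; acetic anhydride, CC(=O)OC(C)=O
Why: 1,2-Addition of methyllithium to the C8 ketone should take place on the α face because the β face is closed by the syn-axial 10β-methyl group, which sets the 8α-methyl 8β-oxygen centre, and the hindered tertiary oxygen is acetylated as its alkoxide in the same flask.

Step 18
Reactants: 26 8β-acetoxy-8α-methyl 7β-benzyl ether
Product: 27 8β-acetoxy 7β-alcohol
Conditions: H2 (1 atm), Pd/C, EtOAc, rt
Reagents that add atoms: none
Why: Hydrogenolysis of the benzyl ether frees the C7 hydroxyl under neutral conditions that do not promote acetyl migration from the tertiary to the secondary oxygen.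

Step 19
Reactants: 27 8β-acetoxy 7β-alcohol
Product: 28 8β-acetoxy 7-ketone
Conditions: IBX, DMSO, rt
Reagents that add atoms: none
Why: Hypervalent iodine oxidation with IBX converts the secondary alcohol into the C7 ketone without cleaving the C7–C8 bond and without touching the acetal or the silyl ether.

Step 20
Reactants: 28 8β-acetoxy 7-ketone
Product: 29 lactol (15-hydroxy)
Conditions: HCl (0.5 M aq.), THF, rt
Reagents that add atoms: water, O
Why: Mild acetal hydrolysis of the furanoside-type methyl acetal gives the lactol as an anomeric mixture under conditions that the tertiary acetate and the primary TIPS ether should survive.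

Step 21
Reactants: 29 lactol
Product: 31 C19 silyl ether of the target (14,15-enol ether), via lactol mesylate 30 (not isolated)
Conditions: MsCl, Et3N, CH2Cl2, −20 °C to reflux
Reagents that add atoms: none
Why: Sulfonylation of the anomeric hydroxyl and amine-induced loss of methanesulfonic acid across C14–C15 give the 2,3-dihydrofuran (lactol dehydration), C14 carrying the only β-hydrogens.

Step 22
Reactants: 31 C19 silyl ether of the target
Product: 32 target (CNP0239339.1)
Conditions: TBAF, AcOH (1:1), THF, rt to 40 °C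
Reagents that add atoms: none
Why: Buffered fluoride desilylation frees the C19 alcohol without acid, which the enol ether would not tolerate, and without free alkoxide, which could attack the α-keto acetate.

**Compound list**

1 | (+)-podocarpic acid, 12-hydroxypodocarpa-8,11,13-trien-19-oic acid (4β-CO2H, 4α-CH3, 5α-H, 10β-CH3) | C1C[C@H]2[C@@](C)(C(=O)O)CCC[C@]2(C)c2cc(O)ccc12 | starting material
2 | podocarpa-8,11,13-triene-12,19-diol | C1C[C@H]2[C@@](C)(CO)CCC[C@]2(C)c2cc(O)ccc12 | intermediate
3 | 12,19-bis(triisopropylsilyloxy)podocarpa-8,11,13-triene | C1C[C@H]2[C@@](C)(CO[Si](C(C)C)(C(C)C)C(C)C)CCC[C@]2(C)c2cc(O[Si](C(C)C)(C(C)C)C(C)C)ccc12 | intermediate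
4 | 12,19-bis(triisopropylsilyloxy)podocarpa-8,11,13-trien-7-one | O=C1C[C@H]2[C@@](C)(CO[Si](C(C)C)(C(C)C)C(C)C)CCC[C@]2(C)c2cc(O[Si](C(C)C)(C(C)C)C(C)C)ccc12 | intermediate
5 | aryl lactone, 7a-oxa-B-homo analogue of 4 (ring C5–C6–C7(=O)–O–C8–C9–C10) | O=C1C[C@H]2[C@@](C)(CO[Si](C(C)C)(C(C)C)C(C)C)CCC[C@]2(C)c2cc(O[Si](C(C)C)(C(C)C)C(C)C)ccc2O1 | intermediate
6 | phenol Weinreb amide: ring A (4α-CH3, 4β-CH2OTIPS, 5α-H, 10β-CH3) with CH2C(O)N(OMe)Me on C5 and 2-hydroxy-5-(triisopropylsilyloxy)phenyl on C10 | CON(C)C(=O)C[C@H]1[C@@](C)(CO[Si](C(C)C)(C(C)C)C(C)C)CCC[C@]1(C)c1cc(O[Si](C(C)C)(C(C)C)C(C)C)ccc1O | intermediate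
7 | (1S,2S,3S)-2-[2-[methoxy(methyl)amino]-2-oxoethyl]-1,3-dimethyl-3-[(triisopropylsilyloxy)methyl]cyclohexane-1-carboxylic acid (CO2H = C9 on C10) | CON(C)C(=O)C[C@H]1[C@@](C)(CO[Si](C(C)C)(C(C)C)C(C)C)CCC[C@]1(C)C(=O)O | intermediate
8 | 3-bromo-1,1-dimethoxypropane | BrCCC(OC)OC | starting material
9 | lithium acetylide ethylenediamine complex | [Li]C#C.NCCN | starting material
10 | 5,5-dimethoxypent-1-yne | C#CCCC(OC)OC | intermediate
11 | acid chloride of 7 (formed and used in the flask) | CON(C)C(=O)C[C@H]1[C@@](C)(CO[Si](C(C)C)(C(C)C)C(C)C)CCC[C@]1(C)C(Cl)=O | intermediate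
12 | alkynyl ketone, C10–C9(=O)–C11≡C12–CH2CH2CH(OMe)2, C7 Weinreb amide and 19-OTIPS retained | CON(C)C(=O)C[C@H]1[C@@](C)(CO[Si](C(C)C)(C(C)C)C(C)C)CCC[C@]1(C)C(=O)C#CCCC(OC)OC | intermediate
13 | allenyl ketone isomer of 12, C9(=O)–C11H=C12=C13H–CH2CH(OMe)2 (allene axis unassigned; formed and used in the flask) | CON(C)C(=O)C[C@H]1[C@@](C)(CO[Si](C(C)C)(C(C)C)C(C)C)CCC[C@]1(C)C(=O)C=C=CCC(OC)OC | intermediate
14 | furan Weinreb amide, 5-(2,2-dimethoxyethyl)furan-2-yl on C10 | CON(C)C(=O)C[C@H]1[C@@](C)(CO[Si](C(C)C)(C(C)C)C(C)C)CCC[C@]1(C)c1ccc(CC(OC)OC)o1 | intermediate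
15 | ethynylmagnesium bromide | C#C[Mg]Br | starting material
16 | furan ynone, as 14 with C7(=O)–C8≡C16H on the C5 arm | C#CC(=O)C[C@H]1[C@@](C)(CO[Si](C(C)C)(C(C)C)C(C)C)CCC[C@]1(C)c1ccc(CC(OC)OC)o1 | intermediate
17 | oxanorbornadiene: 7-oxabicyclo[2.2.1]hepta-2,5-diene with bridgeheads C9 and C13, 9α-O bridge, C11=C12, C8=C16 conjugated to the C7 ketone of ring B, CH2CH(OMe)2 on C13 | O=C1C[C@H]2[C@@](C)(CO[Si](C(C)C)(C(C)C)C(C)C)CCC[C@]2(C)[C@@]23C=C[C@](CC(OC)OC)(O3)C=C12 | intermediate
18 | oxanorbornene enone (11,12-dihydro-17) | O=C1C[C@H]2[C@@](C)(CO[Si](C(C)C)(C(C)C)C(C)C)CCC[C@]2(C)[C@@]23CC[C@](CC(OC)OC)(O3)C=C12 | intermediate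
19 | 7β-allylic alcohol of 18 | O[C@H]1C[C@H]2[C@@](C)(CO[Si](C(C)C)(C(C)C)C(C)C)CCC[C@]2(C)[C@@]23CC[C@](CC(OC)OC)(O3)C=C12 | intermediate
20 | 7β-benzyl ether of 19 | C(c1ccccc1)O[C@H]1C[C@H]2[C@@](C)(CO[Si](C(C)C)(C(C)C)C(C)C)CCC[C@]2(C)[C@@]23CC[C@](CC(OC)OC)(O3)C=C12 | intermediate
21 | ozonide of 20, 1,2,4-trioxolane across C8 and C16 (configuration at C8 and C16 unassigned; formed and used in the flask) | C(c1ccccc1)O[C@H]1C[C@H]2[C@@](C)(CO[Si](C(C)C)(C(C)C)C(C)C)CCC[C@]2(C)[C@@]23CC[C@](CC(OC)OC)(O3)C4OOC12O4 | intermediate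
22 | keto aldehyde: 7β-benzyloxy-9α,13-epoxy-15,15-dimethoxy-8-oxo-19-(triisopropylsilyloxy)-17-norlabdan-16-al, C16 cis to C8 on the oxolane | O=C1[C@@H](OCc2ccccc2)C[C@H]2[C@@](C)(CO[Si](C(C)C)(C(C)C)C(C)C)CCC[C@]2(C)[C@@]12CC[C@@](CC(OC)OC)(C=O)O2 | intermediate
23 | hydroxy acetal, 16-alcohol of 22 (formed and used in the flask) | O=C1[C@@H](OCc2ccccc2)C[C@H]2[C@@](C)(CO[Si](C(C)C)(C(C)C)C(C)C)CCC[C@]2(C)[C@@]12CC[C@@](CC(OC)OC)(CO)O2 | intermediate
24 | 7β-benzyloxy-9α,13:15,16-diepoxy-15-methoxy-19-(triisopropylsilyloxy)-17-norlabdan-8-one (C15 anomers) | O=C1[C@@H](OCc2ccccc2)C[C@H]2[C@@](C)(CO[Si](C(C)C)(C(C)C)C(C)C)CCC[C@]2(C)[C@@]12CC[C@]1(CC(OC)OC1)O2 | intermediate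
25 | lithium 8β-alkoxide, 8α-methyl adduct of 24 (formed and used in the flask) | [Li]O[C@@]1(C)[C@@H](OCc2ccccc2)C[C@H]2[C@@](C)(CO[Si](C(C)C)(C(C)C)C(C)C)CCC[C@]2(C)[C@@]12CC[C@]1(CC(OC)OC1)O2 | intermediate
26 | 8β-acetoxy-7β-benzyloxy-9α,13:15,16-diepoxy-15-methoxy-19-(triisopropylsilyloxy)labdane | CC(=O)O[C@@]1(C)[C@@H](OCc2ccccc2)C[C@H]2[C@@](C)(CO[Si](C(C)C)(C(C)C)C(C)C)CCC[C@]2(C)[C@@]12CC[C@]1(CC(OC)OC1)O2 | intermediate
27 | 8β-acetoxy-9α,13:15,16-diepoxy-15-methoxy-19-(triisopropylsilyloxy)labdan-7β-ol | CC(=O)O[C@@]1(C)[C@@H](O)C[C@H]2[C@@](C)(CO[Si](C(C)C)(C(C)C)C(C)C)CCC[C@]2(C)[C@@]12CC[C@]1(CC(OC)OC1)O2 | intermediate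
28 | 8β-acetoxy-9α,13:15,16-diepoxy-15-methoxy-19-(triisopropylsilyloxy)labdan-7-one | CC(=O)O[C@@]1(C)C(=O)C[C@H]2[C@@](C)(CO[Si](C(C)C)(C(C)C)C(C)C)CCC[C@]2(C)[C@@]12CC[C@]1(CC(OC)OC1)O2 | intermediate
29 | lactol, 15-hydroxy analogue of 28 | CC(=O)O[C@@]1(C)C(=O)C[C@H]2[C@@](C)(CO[Si](C(C)C)(C(C)C)C(C)C)CCC[C@]2(C)[C@@]12CC[C@]1(CC(O)OC1)O2 | intermediate
30 | lactol mesylate, 15-methanesulfonate of 29 (formed and used in the flask) | CC(=O)O[C@@]1(C)C(=O)C[C@H]2[C@@](C)(CO[Si](C(C)C)(C(C)C)C(C)C)CCC[C@]2(C)[C@@]12CC[C@]1(CC(OS(C)(=O)=O)OC1)O2 | intermediate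
31 | 8β-acetoxy-9α,13:15,16-diepoxy-19-(triisopropylsilyloxy)labd-14-en-7-one | CC(=O)O[C@@]1(C)C(=O)C[C@H]2[C@@](C)(CO[Si](C(C)C)(C(C)C)C(C)C)CCC[C@]2(C)[C@@]12CC[C@]1(C=COC1)O2 | intermediate
32 | (13R)-8β-acetoxy-9α,13:15,16-diepoxy-19-hydroxylabd-14-en-7-one, (4S,5S,8R,9S,10S,13R) | CC(=O)O[C@@]1(C)C(=O)C[C@H]2[C@@](C)(CO)CCC[C@]2(C)[C@@]12CC[C@]1(C=COC1)O2 | target

**Step count**

Total: 22 steps. Longest linear sequence: 21 steps (steps 1–6 and 8–22) from (+)-podocarpic acid; step 7 prepares alkyne 10 on a side branch.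

**Steps most likely to fail, with fallbacks**

Step 11. The ynone may attack the wrong furan face, or the two faces may react at similar rates, because the preference for an axial oxygen bridge rests only on a conformational argument. The fallback replaces kinetic by thermodynamic selection and uses an acetylene equivalent whose cycloaddition is reversible. Setting out from 16, conjugate addition of PhSO2Na (AcOH, MeOH, 0 °C) should give the (E)-β-phenylsulfonyl enone F1. Warming F1 in toluene lets the furan and the sulfonyl enone add and revert until the more stable cage accumulates, expected to be the one with the oxygen bridge axial and anti to the 10β-methyl group; this is the sulfonyl cycloadduct F2, whose C8 and C16 configuration is immaterial. DBU then expels benzenesulfinate across C8–C16 and the route is rejoined at 17.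

Step 17. The methyl nucleophile may add on the β face, giving the C8 epimer, or enolisation toward C7 may outpace addition. The fallback delivers the oxygen, not the carbon, from whichever face is open, which gives the complementary C8 configuration. Setting out from 24, Wittig methylenation (Ph3P=CH2 from Ph3PCH3Br and KOtBu, PhMe, 80 °C) would give the 8(17)-methylene compound F5. Epoxidation (mCPBA, NaHCO3, CH2Cl2) would give the 8β,17-epoxide F6, and LiAlH4 would open it at the methylene terminus to the tertiary alcohol F7. Deprotonation with KN(SiMe3)2 and acetylation with Ac2O return the sequence to 26.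

Step 16. Hydride may also reduce the doubly α-oxygenated C8 ketone, or the keto aldehyde may close by aldol or hemiketal formation before the aldehyde is reduced. The fallback gives up chemoselective reduction. Setting out from 22, NaBH4 (excess, MeOH, 0 °C) reduces both carbonyl groups to the C8,C16-diol F3. PPTS (CH2Cl2, 4 Å MS) closes the primary C16 hydroxyl onto the C15 acetal to give the hydroxy cyclic acetal F4. IBX (DMSO, rt) then re-oxidises the C8 carbinol and the route is rejoined at 24.

**Further compounds**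

F1 | step 11 | (E)-β-phenylsulfonyl enone, C7(=O)–C8H=C16H–SO2Ph on the C5 arm of the furan | O=C(/C=C/S(=O)(=O)c1ccccc1)C[C@H]1[C@@](C)(CO[Si](C(C)C)(C(C)C)C(C)C)CCC[C@]1(C)c1ccc(CC(OC)OC)o1
F2 | step 11 | sulfonyl cycloadduct, 7-oxanorbornene with C8–H and C16–SO2Ph (C8 and C16 unassigned) | O=C1C[C@H]2[C@@](C)(CO[Si](C(C)C)(C(C)C)C(C)C)CCC[C@]2(C)[C@@]23C=C[C@](CC(OC)OC)(O3)C(S(=O)(=O)c4ccccc4)C12
F3 | step 16 | C8,C16-diol from 22 (C8 carbinol unassigned) | OC1[C@@H](OCc2ccccc2)C[C@H]2[C@@](C)(CO[Si](C(C)C)(C(C)C)C(C)C)CCC[C@]2(C)[C@@]12CC[C@@](CC(OC)OC)(CO)O2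
F4 | step 16 | hydroxy cyclic acetal, 8-alcohol corresponding to 24 (C8 carbinol unassigned) | OC1[C@@H](OCc2ccccc2)C[C@H]2[C@@](C)(CO[Si](C(C)C)(C(C)C)C(C)C)CCC[C@]2(C)[C@@]12CC[C@]1(CC(OC)OC1)O2
F5 | step 17 | 8(17)-methylene compound from 24 | C=C1[C@@H](OCc2ccccc2)C[C@H]2[C@@](C)(CO[Si](C(C)C)(C(C)C)C(C)C)CCC[C@]2(C)[C@@]12CC[C@]1(CC(OC)OC1)O2
F6 | step 17 | 8β,17-epoxide (spiro-oxirane with oxygen β) | C1O[C@]12[C@@H](OCc3ccccc3)C[C@H]3[C@@](C)(CO[Si](C(C)C)(C(C)C)C(C)C)CCC[C@]3(C)[C@@]24CC[C@]5(CC(OC)OC5)O4
F7 | step 17 | tertiary alcohol, 8α-methyl-8β-ol (neutral form of 25) | O[C@@]1(C)[C@@H](OCc2ccccc2)C[C@H]2[C@@](C)(CO[Si](C(C)C)(C(C)C)C(C)C)CCC[C@]2(C)[C@@]12CC[C@]1(CC(OC)OC1)O2
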